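**Plan**
- Cuts: the C6 and C7 acetates come off first. The ring is then cut at C8–C12, which turns the cyclopentenone into a 3-chloro-5-alkyl-2-furylcarbinol. The carbinol is cut at C8–C9 into a lithiated furan and a C1–C8 aldehyde.
- Enabling feature: the ring C8–C9(=O)–C10(Cl)=C11–C12(OH) is a 4-hydroxycyclopent-2-enone whose carbinol carbon C12 adjoins the C8–H carbon. This matches a 2-furylcarbinol in carbon count and oxidation level: C9–C12 are the four furan carbons, C8 is the carbinol carbon, and the C10 chlorine is a furan C3 chlorine.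
- Forward order: aldehyde 9 (7 steps) and chlorofuran 19 (5 steps) are joined. The only carbocycle is then closed while the furan is consumed. C8 is equilibrated, the dioxolane helper ring is removed, and O6 and O7 are acetylated.
- Stereochemistry: C6 and C7 come from D-threitol and C5 from a reagent-controlled allylboration. The C8 carbinol mixture is erased in the ring closure, which is stereoconvergent.
- C12 is set by the torquoselective 4π closure under control of C7. C8 is set by thermodynamic epimerisation. The Z-alkene comes from (Z)-oct-2-en-1-ol.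

Key step: step 14

Remark: prostanoid numbering is used (C1 = ester carbon; C8 and C12 = ring carbons that carry the chains). Read from the SMILES, the C12 hydroxyl and the C8 side chain are cis on the ring. The 4,5-trans product of the ring closure is therefore the C8 epimer, and it is corrected in step 15.

**Route**

Step 1
Reactants: 1 (−)-2,3-O-isopropylidene-D-threitol
Product: 2 {(4R,5R)-5-[(benzyloxy)methyl]-2,2-dimethyl-1,3-dioxolan-4-yl}methanol
Conditions: NaH (1 equiv), BnBr (1 equiv), n-Bu4NI (cat.), THF, 0 °C → rt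
Reagents that add atoms: benzyl bromide, BrCc1ccccc1
Why: Williamson mono-alkylation of a C2-symmetric diol, in which either hydroxyl gives the same mono-ether and no stereocentre is touched.

Step 2
Reactants: 2 mono-benzyl ether
Product: 3 4-O-benzyl-2,3-O-isopropylidene-D-threose, (4S,5R)-5-[(benzyloxy)methyl]-2,2-dimethyl-1,3-dioxolane-4-carbaldehyde
Conditions: TEMPO (cat.), PhI(OAc)2, CH2Cl2, rt
Reagents that add atoms: none
Why: TEMPO/PhI(OAc)2 oxidation stops at the aldehyde under near-neutral conditions, so the α-alkoxy centre, already the more stable trans-dioxolane epimer, is kept.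

Step 3
Reactants: 3 aldehyde
Product: 5 (1S)-1-{(4R,5R)-5-[(benzyloxy)methyl]-2,2-dimethyl-1,3-dioxolan-4-yl}but-3-en-1-ol, via its diisopinocampheylborinate 4 (not isolated)
Conditions: (−)-Ipc2B(allyl), Et2O, −78 °C; then NaOH, H2O2, 0 °C → rt
Reagents that add atoms: (−)-B-allyldiisopinocampheylborane (from (+)-α-pinene), C=CCB([C@@H]1C[C@@H]2C[C@H]([C@H]1C)C2(C)C)[C@@H]1C[C@@H]2C[C@H]([C@H]1C)C2(C)C
Why: Brown asymmetric allylboration through a closed chair transition state, in which the reagent overrides the modest Felkin (anti) bias of the aldehyde and should set C5 as S, syn to O6.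

Step 4
Reactants: 5 homoallylic alcohol
Product: 6 (1S)-1-{(4R,5R)-5-[(benzyloxy)methyl]-2,2-dimethyl-1,3-dioxolan-4-yl}but-3-enyl acetate
Conditions: Ac2O, pyridine, DMAP (cat.), CH2Cl2, 0 °C → rt
Reagents that add atoms: acetic anhydride, CC(=O)OC(C)=O
Why: DMAP-catalysed acylation installs the final C5 acetate early, so a free 5-hydroxy ester, which would lactonise, never appears.

Step 5
Reactants: 6 acetate
Product: 7 methyl (2E,5S)-5-acetoxy-5-{(4R,5R)-5-[(benzyloxy)methyl]-2,2-dimethyl-1,3-dioxolan-4-yl}pent-2-enoate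
Conditions: methyl acrylate (excess), Hoveyda–Grubbs II (cat.), CH2Cl2, 40 °C
Reagents that add atoms: methyl acrylate, C=CC(=O)OC
Why: Olefin cross-metathesis of a terminal (type I) alkene with an acrylate (type II) is selective for the E-enoate and adds C2 and C1 with the methyl ester in place.

Step 6
Reactants: 7 enoate
Product: 8 methyl (5S)-5-acetoxy-5-[(4R,5R)-5-(hydroxymethyl)-2,2-dimethyl-1,3-dioxolan-4-yl]pentanoate
Conditions: H2 (1 atm), Pd/C, EtOAc–MeOH, rt
Reagents that add atoms: none
Why: Heterogeneous hydrogenation saturates the enoate and hydrogenolyses the benzyl ether in one operation, before any alkene or C–Cl bond of the target is present.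

Step 7
Reactants: 8 primary alcohol
Product: 9 methyl (5S)-5-acetoxy-5-[(4R,5S)-5-formyl-2,2-dimethyl-1,3-dioxolan-4-yl]pentanoate (C1–C8 aldehyde; the descriptor at C7 changes, the geometry does not)
Conditions: TEMPO (cat.), PhI(OAc)2, CH2Cl2, rt
Reagents that add atoms: none
Why: The same mild TEMPO oxidation tolerates acetate, ester and acetonide, and it leaves C7 as the favoured trans-dioxolane epimer.

Step 8
Reactants: 10 (Z)-oct-2-en-1-ol
Product: 11 (Z)-1-bromooct-2-ene
Conditions: CBr4, PPh3, CH2Cl2, 0 °C
Reagents that add atoms: carbon tetrabromide, BrC(Br)(Br)Br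
Why: Appel bromination is an SN2 displacement at the primary allylic carbon under neutral conditions, so the Z geometry is kept.

Step 9
Reactants: 12 furan; 11 (Z)-1-bromooct-2-ene
Product: 14 2-[(Z)-oct-2-enyl]furan, via furan-2-yllithium 13 (not isolated)
Conditions: n-BuLi, THF, −78 → 0 °C; then 11, −78 °C → rt
Reagents that add atoms: none
Why: α-Lithiation of furan followed by SN2 alkylation with a primary allylic bromide is standard and keeps the alkene Z and skipped.

Step 10
Reactants: 14 2-[(Z)-oct-2-enyl]furan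
Product: 15 2-bromo-5-[(Z)-oct-2-enyl]furan
Conditions: NBS, DMF, −20 → 0 °C, dark
Reagents that add atoms: N-bromosuccinimide, O=C1CCC(=O)N1Br
Why: Electrophilic bromination of a 2-alkylfuran takes place at the free α-position much faster than at the isolated alkene.

Step 11
Reactants: 15 2-bromo-5-[(Z)-oct-2-enyl]furan
Product: 17 4-bromo-2-[(Z)-oct-2-enyl]furan, via 3-bromo-5-[(Z)-oct-2-enyl]furan-2-yllithium 16 (not isolated)
Conditions: LDA, THF, −78 °C; then MeOH
Reagents that add atoms: none
Why: In this halogen dance, lithiation next to bromine and Br/Li transfers funnel into the most stable anion (α-lithio, flanked by O and Br), and protonation leaves bromine at the β-carbon next to the free α-position.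

Step 12
Reactants: 17 4-bromo-2-[(Z)-oct-2-enyl]furan
Product: 19 4-chloro-2-[(Z)-oct-2-enyl]furan, via 5-[(Z)-oct-2-enyl]furan-3-yllithium 18 (not isolated)
Conditions: n-BuLi, Et2O, −78 °C; then C2Cl6, −78 °C → rt
Reagents that add atoms: hexachloroethane, ClC(Cl)(Cl)C(Cl)(Cl)Cl
Why: Bromine–lithium exchange at −78 °C, where 3-furyllithiums keep their position, is followed by electrophilic chlorination with hexachloroethane.

Step 13
Reactants: 19 4-chloro-2-[(Z)-oct-2-enyl]furan; 9 aldehyde
Product: 21 methyl (5S)-5-acetoxy-5-[(4R,5R)-5-{[3-chloro-5-((Z)-oct-2-enyl)furan-2-yl](hydroxy)methyl}-2,2-dimethyl-1,3-dioxolan-4-yl]pentanoate (both C8 epimers), via 3-chloro-5-[(Z)-oct-2-enyl]furan-2-yllithium 20 (not isolated)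
Conditions: LDA, THF, −78 °C; then 9, −78 °C; H2O quench
Reagents that add atoms: none
Why: Directed α-lithiation removes the proton flanked by ring oxygen and chlorine, 1,2-addition to the α-alkoxy aldehyde outruns attack on the esters at −78 °C, and the C8 mixture is harmless because step 14 erases that centre.

Step 14
Reactants: 21 furylcarbinol (C8 epimer mixture)
Product: 22 (5S,6R,7R,8S,12S)-cyclopentenone: methyl (5S)-5-acetoxy-5-{(4R,5R)-5-[(1S,2S)-4-chloro-2-hydroxy-2-((Z)-oct-2-enyl)-5-oxocyclopent-3-enyl]-2,2-dimethyl-1,3-dioxolan-4-yl}pentanoate (hydroxyl trans to the side chain)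
Conditions: Dy(OTf)3 (10 mol %), t-BuOH–H2O (5:1), 80 °C
Reagents that add atoms: water, O
Why: Piancatelli rearrangement: Dy(III)-assisted loss of the C8 hydroxyl from either epimer gives the same furfuryl cation, water adds at the distal furan carbon (C12), the hemiketal opens to the 1,4-dihydroxypentadienyl cation C8–C9(OH)–C10(Cl)–C11–C12(OH), and a thermal conrotatory 4π electrocyclisation joins C8 to C12 before proton loss from O9 unveils the 2-chloroenone. The closest known reaction is the rearrangement of 5-alkyl-2-furylcarbinols to 4-alkyl-4-hydroxy-5-substituted cyclopent-2-enones with Zn(II) or Dy(III) salts in aqueous solvent. The single ring C8–C12 closes in the 4π-conrotatory mode (formally a 5-(enolendo)-exo-trig aldol bond) while the furan ring is consumed. The C8/C12 relative configuration follows from the out,out cation (O12 and C7 both outward, C7 held there by the C10 chlorine), which places the new hydroxyl trans to the C8 substituent. The sense of conrotation, and so 12S, is set by C7: A1,3 strain with O9 holds C7–H in the cation plane, and the termini turn so that the small tied-back O7 rather than C6 faces the inward-turning C13 methylene, with the C7–C6 bond anti to the forming bond, which gives (8S,12S). The step needs regioselectivity (water at C12, enol formed only at C8=C9 and never at C13), secured by the position of the leaving group, and chemoselectivity toward acetonide, esters and the skipped Z-alkene, secured by the weakly acidic catalytic medium and the activating 5-alkyl group.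

Step 15
Reactants: 22 (8S,12S)-cyclopentenone
Product: 23 (5S,6R,7R,8R,12S)-cyclopentenone (C8 epimer of 22; side chain trans to the octenyl chain, cis to the hydroxyl)
Conditions: KOAc, MeOH, rt; recovered 22 resubmitted
Reagents that add atoms: none
Why: Base-mediated α-epimerisation under thermodynamic control (the type of equilibration that turns cis-2,3-dialkylcyclopentanones into trans) moves the bulky dioxolanyl chain at C8, the only enolisable stereocentre, away from the octenyl chain, and reprotonation outruns β-elimination because O7 (alkoxide) and O12 (hydroxide) are poor leaving groups.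

Step 16
Reactants: 23 (8R,12S)-cyclopentenone acetonide
Product: 24 methyl (5S,6S,7R)-5-acetoxy-7-[(1R,2S)-4-chloro-2-hydroxy-2-((Z)-oct-2-enyl)-5-oxocyclopent-3-enyl]-6,7-dihydroxyheptanoate
Conditions: TFA–H2O, CH2Cl2, 0 °C
Reagents that add atoms: none
Why: In this acid hydrolysis of the isopropylidene ketal, the C12 alcohol does not ionise because its cation would be conjugated to the electron-poor chloroenone, and any acetyl shift among O5–O7 is levelled in step 17.

Step 17
Reactants: 24 diol
Product: 25 punaglandin 2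
Conditions: Ac2O, pyridine, 0 °C → rt (no DMAP)
Reagents that add atoms: acetic anhydride, CC(=O)OC(C)=O
Why: Pyridine-mediated acetylation acylates the two secondary alcohols and leaves the hindered tertiary C12 alcohol free, and the weak base and low temperature avoid E1cB loss of the new C7 acetate.

**Compound list**
1 | (−)-2,3-O-isopropylidene-D-threitol, [(4R,5R)-2,2-dimethyl-1,3-dioxolane-4,5-diyl]dimethanol | OC[C@H]1OC(C)(C)O[C@@H]1CO | starting material
2 | {(4R,5R)-5-[(benzyloxy)methyl]-2,2-dimethyl-1,3-dioxolan-4-yl}methanol | c1ccccc1COC[C@H]1OC(C)(C)O[C@@H]1CO | intermediate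
3 | 4-O-benzyl-2,3-O-isopropylidene-D-threose | c1ccccc1COC[C@H]1OC(C)(C)O[C@@H]1C=O | intermediate
4 | diisopinocampheylborinate of 5 | c1ccccc1COC[C@H]1OC(C)(C)O[C@@H]1[C@H](CC=C)OB([C@@H]1C[C@@H]2C[C@H]([C@H]1C)C2(C)C)[C@@H]1C[C@@H]2C[C@H]([C@H]1C)C2(C)C | intermediate (not isolated)
5 | (1S)-1-{(4R,5R)-5-[(benzyloxy)methyl]-2,2-dimethyl-1,3-dioxolan-4-yl}but-3-en-1-ol | c1ccccc1COC[C@H]1OC(C)(C)O[C@@H]1[C@H](CC=C)O | intermediate
6 | acetate of 5 | c1ccccc1COC[C@H]1OC(C)(C)O[C@@H]1[C@H](CC=C)OC(C)=O | intermediate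
7 | methyl (2E,5S)-5-acetoxy-5-{(4R,5R)-5-[(benzyloxy)methyl]-2,2-dimethyl-1,3-dioxolan-4-yl}pent-2-enoate | c1ccccc1COC[C@H]1OC(C)(C)O[C@@H]1[C@H](C/C=C/C(=O)OC)OC(C)=O | intermediate
8 | methyl (5S)-5-acetoxy-5-[(4R,5R)-5-(hydroxymethyl)-2,2-dimethyl-1,3-dioxolan-4-yl]pentanoate | OC[C@H]1OC(C)(C)O[C@@H]1[C@H](CCCC(=O)OC)OC(C)=O | intermediate
9 | methyl (5S)-5-acetoxy-5-[(4R,5S)-5-formyl-2,2-dimethyl-1,3-dioxolan-4-yl]pentanoate | O=C[C@H]1OC(C)(C)O[C@@H]1[C@H](CCCC(=O)OC)OC(C)=O | intermediate
10 | (Z)-oct-2-en-1-ol | CCCCC/C=C\CO | starting material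
11 | (Z)-1-bromooct-2-ene | CCCCC/C=C\CBr | intermediate
12 | furan | c1ccoc1 | starting material
13 | furan-2-yllithium | [Li]c1ccco1 | intermediate (not isolated)
14 | 2-[(Z)-oct-2-enyl]furan | CCCCC/C=C\Cc1ccco1 | intermediate
15 | 2-bromo-5-[(Z)-oct-2-enyl]furan | CCCCC/C=C\Cc1ccc(Br)o1 | intermediate
16 | 3-bromo-5-[(Z)-oct-2-enyl]furan-2-yllithium | CCCCC/C=C\Cc1cc(Br)c([Li])o1 | intermediate (not isolated)
17 | 4-bromo-2-[(Z)-oct-2-enyl]furan | CCCCC/C=C\Cc1cc(Br)co1 | intermediate
18 | 5-[(Z)-oct-2-enyl]furan-3-yllithium | CCCCC/C=C\Cc1cc([Li])co1 | intermediate (not isolated)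
19 | 4-chloro-2-[(Z)-oct-2-enyl]furan | CCCCC/C=C\Cc1cc(Cl)co1 | intermediate
20 | 3-chloro-5-[(Z)-oct-2-enyl]furan-2-yllithium | CCCCC/C=C\Cc1cc(Cl)c([Li])o1 | intermediate (not isolated)
21 | furylcarbinol, (5S,6R,7R), both C8 epimers | CCCCC/C=C\Cc1cc(Cl)c(o1)C(O)[C@H]1OC(C)(C)O[C@@H]1[C@H](CCCC(=O)OC)OC(C)=O | intermediate
22 | (5S,6R,7R,8S,12S)-5-acetoxy-6,7-O-isopropylidene chlorocyclopentenone (8-epimer) | CCCCC/C=C\C[C@@]1(O)C=C(Cl)C(=O)[C@H]1[C@H]2OC(C)(C)O[C@@H]2[C@H](CCCC(=O)OC)OC(C)=O | intermediate
23 | (5S,6R,7R,8R,12S)-5-acetoxy-6,7-O-isopropylidene chlorocyclopentenone | CCCCC/C=C\C[C@@]1(O)C=C(Cl)C(=O)[C@@H]1[C@H]2OC(C)(C)O[C@@H]2[C@H](CCCC(=O)OC)OC(C)=O | intermediate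
24 | (5S,6S,7R,8R,12S)-5-acetoxy-6,7-diol | CCCCC/C=C\C[C@@]1(O)C=C(Cl)C(=O)[C@@H]1[C@@H](O)[C@H](O)[C@H](CCCC(=O)OC)OC(C)=O | intermediate
25 | punaglandin 2 | CCCCC/C=C\C[C@@]1(O)C=C(Cl)C(=O)[C@@H]1[C@@H](OC(C)=O)[C@H](OC(C)=O)[C@H](CCCC(=O)OC)OC(C)=O | target

Total step count: 17. Longest linear sequence: 12 (steps 1–7 and 13–17).

**Steps most likely to fail**

**Step 14.**
- Risk: ionisation of the carbinol may be slow, because the C7 oxygen and the ring chlorine both destabilise the furfuryl cation.
- Forcing the reaction could strip the acetonide before the closure, which would erode the torquoselectivity. It could also allow a 1,2-hydride shift from C7, or move the skipped alkene into conjugation.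
- Fallback: chlorine is brought in after the ring closure. The sequence sets out from bromofuran 15 and aldehyde 9 and comes back at 23.
- Bromine–lithium exchange on 15 (n-BuLi, THF, −78 °C) would give 5-[(Z)-oct-2-enyl]furan-2-yllithium F1. This adds to 9 to give the chlorine-free furylcarbinol F2.
- F2 belongs to the substrate class on which the rearrangement is best known. It should close under milder conditions to the chlorine-free 8-epi-cyclopentenone F3, which is equilibrated as in step 15 to the chlorine-free 8R-cyclopentenone F4.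
- Weitz–Scheffer epoxidation (t-BuOOH, DBU, 0 °C) attacks only the electron-poor enone and gives the 10,11-epoxy ketone F5.
- Dry HCl opens the epoxide at C10 to the 10-chloro-11-hydroxy ketone F6, which loses water to give 23.

**Step 15.**
- Risk: the enolate may expel O7 or the tertiary hydroxyl (E1cB), or the equilibrium may not lie far enough on the side of the 8R epimer.
- Fallback: kinetic control replaces thermodynamic control. The sequence sets out from 22 and comes back at 23.
- Silylation of the tertiary alcohol (TBSOTf, 2,6-lutidine) would give the 12-O-TBS ether of 22 F7.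
- LiHMDS at −78 °C deprotonates only the ketone and gives the lithium cross-conjugated dienolate F8.
- A bulky phenol (2,6-di-tert-butyl-4-methylphenol) protonates F8 from the octenyl face, because the silyl ether now shields the other face. This gives the 12-O-TBS ether of 23 F9.
- HF·pyridine removes the silyl group and gives 23.

**Step 11.**
- Risk: the halogen migration may stop short or run on. LDA may also deprotonate the doubly activated C13 methylene, which would pull the Z-alkene into conjugation.
- Fallback: a blocking group replaces the halogen migration. The sequence sets out from bromide 11 (with commercial 3-bromofuran) and comes back at 19, replacing steps 9–12.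
- 3-Bromofuran is lithiated with LDA to 3-bromofuran-2-yllithium F10 and silylated (TMSCl) to 3-bromo-2-(trimethylsilyl)furan F11.
- Bromine–lithium exchange gives 2-(trimethylsilyl)furan-3-yllithium F12, which is chlorinated with C2Cl6 to 3-chloro-2-(trimethylsilyl)furan F13.
- With the position next to chlorine blocked, s-BuLi metalates the only free α-position and gives 4-chloro-5-(trimethylsilyl)furan-2-yllithium F14.
- F14 is alkylated with 11 to 3-chloro-5-[(Z)-oct-2-enyl]-2-(trimethylsilyl)furan F15, and TBAF removes silicon to give 19.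

Further compounds
F1 | step 14 | 5-[(Z)-oct-2-enyl]furan-2-yllithium | CCCCC/C=C\Cc1ccc([Li])o1
F2 | step 14 | chlorine-free furylcarbinol (both C8 epimers) | CCCCC/C=C\Cc1ccc(o1)C(O)[C@H]1OC(C)(C)O[C@@H]1[C@H](CCCC(=O)OC)OC(C)=O
F3 | step 14 | chlorine-free 8-epi-cyclopentenone | CCCCC/C=C\C[C@@]1(O)C=CC(=O)[C@H]1[C@H]2OC(C)(C)O[C@@H]2[C@H](CCCC(=O)OC)OC(C)=O
F4 | step 14 | chlorine-free 8R-cyclopentenone | CCCCC/C=C\C[C@@]1(O)C=CC(=O)[C@@H]1[C@H]2OC(C)(C)O[C@@H]2[C@H](CCCC(=O)OC)OC(C)=O
F5 | step 14 | 10,11-epoxy ketone | CCCCC/C=C\C[C@@]1(O)C2OC2C(=O)[C@@H]1[C@H]3OC(C)(C)O[C@@H]3[C@H](CCCC(=O)OC)OC(C)=O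
F6 | step 14 | 10-chloro-11-hydroxy ketone | CCCCC/C=C\C[C@@]1(O)C(O)C(Cl)C(=O)[C@@H]1[C@H]2OC(C)(C)O[C@@H]2[C@H](CCCC(=O)OC)OC(C)=O
F7 | step 15 | 12-O-TBS ether of 22 | CCCCC/C=C\C[C@@]1(O[Si](C)(C)C(C)(C)C)C=C(Cl)C(=O)[C@H]1[C@H]2OC(C)(C)O[C@@H]2[C@H](CCCC(=O)OC)OC(C)=O
F8 | step 15 | lithium cross-conjugated dienolate | CCCCC/C=C\C[C@@]1(O[Si](C)(C)C(C)(C)C)C=C(Cl)C(O[Li])=C1[C@H]2OC(C)(C)O[C@@H]2[C@H](CCCC(=O)OC)OC(C)=O
F9 | step 15 | 12-O-TBS ether of 23 | CCCCC/C=C\C[C@@]1(O[Si](C)(C)C(C)(C)C)C=C(Cl)C(=O)[C@@H]1[C@H]2OC(C)(C)O[C@@H]2[C@H](CCCC(=O)OC)OC(C)=O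
F10 | step 11 | 3-bromofuran-2-yllithium | [Li]c1occc1Br
F11 | step 11 | 3-bromo-2-(trimethylsilyl)furan | C[Si](C)(C)c1occc1Br
F12 | step 11 | 2-(trimethylsilyl)furan-3-yllithium | C[Si](C)(C)c1occc1[Li]
F13 | step 11 | 3-chloro-2-(trimethylsilyl)furan | C[Si](C)(C)c1occc1Cl
F14 | step 11 | 4-chloro-5-(trimethylsilyl)furan-2-yllithium | C[Si](C)(C)c1oc([Li])cc1Cl
F15 | step 11 | 3-chloro-5-[(Z)-oct-2-enyl]-2-(trimethylsilyl)furan | CCCCC/C=C\Cc1cc(Cl)c(o1)[Si](C)(C)C
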